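**Plan**
- Retrosynthetic cuts, in order: C2=CH2 (from a lactone C=O); C5–Br and C3'–Br (each from an axial alcohol, via the C5 and C3' ketones); then O1–C2 and C3–C4 together; last the C4'–Cl/C3'–O pair (chlorolactonization of a limonene-derived acrylic acid).
- Enabling feature: C3 carries an oxygen and the acyl-level C2, and its cyclohexane carbon C1' is 1,3 to C3'. C2 can therefore be tied to O–C3' as a bridged lactone, a 2-oxabicyclo[3.3.1]nonane-3,4-dione, whose C3 ketone has two unlike faces.
- Forward: the cyclohexane comes from (S)-limonene and a temporary lactone ring (ring B) is closed onto it. The key step adds the enolate of 3-hydroxy-3-methylbutan-2-one (O1, C6, C5, C4) to C3 and moves the acyl carbon C2 from O–C3' to O1, which builds the oxane (ring A) and opens ring B.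
- Then C3'–OH is oxidised, both ketones are reduced, both axial alcohols become equatorial bromides, and the lactone is methylenated.
- Stereochemistry: C1' from limonene; C4' (Cl anti to the lactone O) and C3'–O (cis to C1') from the chlorolactonization; C3 from exo attack on the bridged ketone; C5 and the final C3' from equatorial hydride delivery followed by SN2 inversion.

Key step: step 5

Locants used: oxane O1, C2 (=CH2), C3 (OH), C4, C5 (Br), C6 (CMe2); cyclohexane C1' (on C3), C3' (Br), C4' (Cl, CH3). Target = (3S,5R)-5-bromo-3-[(1S,3S,4S)-3-bromo-4-chloro-4-methylcyclohexyl]-6,6-dimethyl-2-methylideneoxan-3-ol. (S)-(−)-Limonene, 3-hydroxy-3-methylbutan-2-one and Cp2TiMe2 solution are taken as purchased.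

**Step 1**
Reactants: 1 (S)-(−)-limonene, (4S)-1-methyl-4-(prop-1-en-2-yl)cyclohex-1-ene
Product: 4 2-[(1S)-4-methylcyclohex-3-en-1-yl]prop-2-en-1-ol, via 10-lithiolimonene 2 (not isolated), via dimethyl allylboronate 3 (not isolated)
Conditions: n-BuLi, TMEDA, hexane, rt; B(OMe)3, THF, −78 °C to rt; H2O2, NaOH, H2O, 0 °C
Reagents that add atoms: hydrogen peroxide, OO
Why: Allylic lithiation–borylation–oxidation: n-BuLi·TMEDA metalates the isopropenyl CH3 selectively, the symmetrical 2-substituted allyllithium is borylated at a CH2 terminus and the C–B bond is oxidised, while the C1' stereocentre is not touched.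

**Step 2**
Reactants: 4 2-[(1S)-4-methylcyclohex-3-en-1-yl]prop-2-en-1-ol
Product: 6 2-[(1S)-4-methylcyclohex-3-en-1-yl]prop-2-enoic acid, via enal 5 (not isolated)
Conditions: TEMPO (cat.), PhI(OAc)2, MeCN/H2O (1:1), rt
Reagents that add atoms: water, O
Why: TEMPO/PhI(OAc)2 (oxoammonium) oxidation takes the primary allylic alcohol through the enal hydrate to the acid and leaves both alkenes and C1' alone.

**Step 3**
Reactants: 6 2-[(1S)-4-methylcyclohex-3-en-1-yl]prop-2-enoic acid
Product: 7 (1S,5S,8S)-8-chloro-8-methyl-4-methylidene-2-oxabicyclo[3.3.1]nonan-3-one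
Conditions: 1,3-dichloro-5,5-dimethylhydantoin, DABCO (10 mol %), CHCl3, −30 °C
Reagents that add atoms: 1,3-dichloro-5,5-dimethylhydantoin, CC1(C)N(Cl)C(=O)N(Cl)C1=O
Why: Chlorolactonization: with the acrylic acid side chain axial the carboxylate can reach only C3' (six-membered lactone; C4' would need a seven-membered bridged ring), so O adds on the C1' face and Cl+ is delivered anti to C4', which fixes C3'–O cis and C4'–Cl trans to the side chain, i.e. (1S,5S,8S).

**Step 4**
Reactants: 7 (1S,5S,8S)-8-chloro-8-methyl-4-methylidene-2-oxabicyclo[3.3.1]nonan-3-one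
Product: 9 (1S,5S,8S)-8-chloro-8-methyl-2-oxabicyclo[3.3.1]nonane-3,4-dione, via spiro-ozonide 8 (not isolated)
Conditions: O3, CH2Cl2, −78 °C; Me2S, −78 °C to rt; dried by azeotrope with toluene
Reagents that add atoms: ozone, [O-][O+]=O
Why: Ozonolysis with reductive work-up cleaves the only remaining C=C, the α-methylene group, to a 1,2-dicarbonyl compound that cannot enolize towards the bridgehead C1', so no stereocentre is at risk.

**Step 5**
Reactants: 9 (1S,5S,8S)-8-chloro-8-methyl-2-oxabicyclo[3.3.1]nonane-3,4-dione; 10 3-hydroxy-3-methylbutan-2-one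
Product: 13 (3S)-3-[(1S,3S,4S)-4-chloro-3-hydroxy-4-methylcyclohexyl]-3-hydroxy-6,6-dimethyloxane-2,5-dione, via dilithium enediolate 11 (not isolated), via bicyclic aldolate 12 (not isolated)
Conditions: 10, LiN(i-Pr)2 (2.2 equiv), THF, −78 °C; add 9, −78 to −20 °C; AcOH, −78 °C
Reagents that add atoms: none
Why: The enolate carbon C4 of dianion 11 adds to the ketone C3 of 9, the most electrophilic and non-enolizable carbonyl, to give aldolate 12, whose tethered tertiary alkoxide O1 then attacks the lactone carbonyl C2 and expels the C3' oxygen, so C3–C4 and O1–C2 form in one flask and the bridged ring is exchanged for the oxane-2,5-dione. The closest known reaction types are the aldol addition of ketone enolates to α-keto esters and alkoxide-induced translactonization (tandem aldol–lactonization). Ring A closes by a 6-exo-trig addition–elimination at C2, helped by the gem-dimethyl group, and the temporary ring B opens in the same event. The one new stereocentre, C3, is set by the bicycle: the enolate should enter on the exo face of the C3 carbonyl (axial on the lactone ring, the side of the one-carbon bridge C2' and of the ring oxygen, which has no axial hydrogen), away from the three-carbon bridge C4'–C6' whose C6' is axial on the neighbouring bridgehead; with C1' and C3' already (S) this gives (3S). The step needs C-attack before O-attack, secured at −78 °C by the hindered, lithium-chelated tertiary alkoxide and the far higher electrophilicity of the ketone, and it needs the ring switch to be downhill, secured by release of a secondary in place of a tertiary alkoxide and of the 1,3-diaxially bridged cyclohexane; the freed alkoxide is trans to the tertiary chloride, so the mixture is quenched cold before epoxide closure can set in.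

**Step 6**
Reactants: 13 (3S)-3-[(1S,3S,4S)-4-chloro-3-hydroxy-4-methylcyclohexyl]-3-hydroxy-6,6-dimethyloxane-2,5-dione
Product: 14 (3S)-3-[(1S,4S)-4-chloro-4-methyl-3-oxocyclohexyl]-3-hydroxy-6,6-dimethyloxane-2,5-dione
Conditions: Dess–Martin periodinane, NaHCO3, CH2Cl2, 0 °C to rt
Reagents that add atoms: none
Why: Dess–Martin oxidation converts the only secondary alcohol to the ketone under buffered, non-basic conditions, so the tertiary C3–OH, the β-hydroxy ketone unit (no retro-aldol) and the quaternary α-chloro centre C4' (no Favorskii reaction, no epimerisation) stay intact.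

**Step 7**
Reactants: 14 (3S)-3-[(1S,4S)-4-chloro-4-methyl-3-oxocyclohexyl]-3-hydroxy-6,6-dimethyloxane-2,5-dione
Product: 15 (3S)-3-[(1S,4S)-4-chloro-4-methyl-3-oxocyclohexyl]-6,6-dimethyl-3-[(triethylsilyl)oxy]oxane-2,5-dione
Conditions: Et3SiOTf, 2,6-lutidine, CH2Cl2, −78 to 0 °C
Reagents that add atoms: triethylsilyl trifluoromethanesulfonate, CC[Si](CC)(CC)OS(=O)(=O)C(F)(F)F
Why: Silylation with a silyl triflate and a hindered base caps the hindered tertiary alcohol without enolizing the ketones, which removes the acidic OH before hydride, phosphonium and titanium reagents are used and places a bulky axial group on C3.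

**Step 8**
Reactants: 15 (3S)-3-[(1S,4S)-4-chloro-4-methyl-3-oxocyclohexyl]-6,6-dimethyl-3-[(triethylsilyl)oxy]oxane-2,5-dione
Product: 16 (3S,5S)-3-[(1S,3R,4S)-4-chloro-3-hydroxy-4-methylcyclohexyl]-5-hydroxy-6,6-dimethyl-3-[(triethylsilyl)oxy]oxan-2-one
Conditions: LiBH(s-Bu)3 (L-Selectride, 2.5 equiv), THF, −78 °C; AcOH, −78 °C
Reagents that add atoms: none
Why: Ketone reduction with a bulky trialkylborohydride, which spares the hindered lactone, should deliver hydride equatorially at both ketones: at C5 anti to the axial C3–OSiEt3 (cyclohexyl equatorial) to give the axial (5S) alcohol, and at C3' in the way usual for 2-chlorocyclohexanones to give the cis-chlorohydrin (3'R), a relation that also excludes epoxide closure; the cold acid quench prevents silyl or acyl migration to the new C5 alkoxide.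

**Step 9**
Reactants: 16 (3S,5S)-3-[(1S,3R,4S)-4-chloro-3-hydroxy-4-methylcyclohexyl]-5-hydroxy-6,6-dimethyl-3-[(triethylsilyl)oxy]oxan-2-one
Product: 17 (3S,5R)-5-bromo-3-[(1S,3S,4S)-3-bromo-4-chloro-4-methylcyclohexyl]-6,6-dimethyl-3-[(triethylsilyl)oxy]oxan-2-one
Conditions: CBr4 (4 equiv), P(n-C8H17)3 (4 equiv), toluene, 70 °C
Reagents that add atoms: carbon tetrabromide, BrC(Br)(Br)Br
Why: Appel reaction: each axial alkoxyphosphonium is displaced by bromide with SN2 inversion, as precedented for 2,2-dimethyloxan-3-ols with CBr4 and trialkylphosphines, turning (5S) into (5R) and (3'R) into (3'S) with both bromides equatorial; an axial leaving group is not antiperiplanar to the ring C–O bond, so ring contraction is not expected.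

**Step 10**
Reactants: 17 (3S,5R)-5-bromo-3-[(1S,3S,4S)-3-bromo-4-chloro-4-methylcyclohexyl]-6,6-dimethyl-3-[(triethylsilyl)oxy]oxan-2-one
Product: 18 {[(3S,5R)-5-bromo-3-[(1S,3S,4S)-3-bromo-4-chloro-4-methylcyclohexyl]-6,6-dimethyl-2-methylideneoxan-3-yl]oxy}triethylsilane
Conditions: Cp2TiMe2 (3 equiv), toluene, 65 °C, dark; filtration through basic alumina
Reagents that add atoms: dimethyltitanocene, C[Ti](C)(C1C=CC=C1)C1C=CC=C1
Why: Petasis methylenation: Cp2Ti=CH2 formed thermally from Cp2TiMe2 converts the lactone C=O into the exocyclic enol ether under neutral conditions that tolerate alkyl bromides, the tertiary chloride and the silyl ether, and with C3 quaternary no endocyclic isomer can form.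

**Step 11**
Reactants: 18 {[(3S,5R)-5-bromo-3-[(1S,3S,4S)-3-bromo-4-chloro-4-methylcyclohexyl]-6,6-dimethyl-2-methylideneoxan-3-yl]oxy}triethylsilane
Product: 19 (3S,5R)-5-bromo-3-[(1S,3S,4S)-3-bromo-4-chloro-4-methylcyclohexyl]-6,6-dimethyl-2-methylideneoxan-3-ol
Conditions: Bu4NF, THF, 0 °C to rt; pH 7 buffer; chromatography on Et3N-deactivated silica
Reagents that add atoms: none
Why: Fluoride desilylation cleaves the Si–O bond without acid, which the 2-methylideneoxane would not survive, and the equatorial bromides and chloride have no antiperiplanar hydrogen, so E2 should not compete.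

**Compound list**
1 | (S)-(−)-limonene, (4S)-1-methyl-4-(prop-1-en-2-yl)cyclohex-1-ene | CC1=CC[C@H](CC1)C(C)=C | starting material
2 | 10-lithiolimonene, {2-[(1S)-4-methylcyclohex-3-en-1-yl]prop-2-en-1-yl}lithium | CC1=CC[C@H](CC1)C(=C)C[Li] | intermediate
3 | dimethyl {2-[(1S)-4-methylcyclohex-3-en-1-yl]prop-2-en-1-yl}boronate | CC1=CC[C@H](CC1)C(=C)CB(OC)OC | intermediate
4 | 2-[(1S)-4-methylcyclohex-3-en-1-yl]prop-2-en-1-ol | CC1=CC[C@H](CC1)C(=C)CO | intermediate
5 | 2-[(1S)-4-methylcyclohex-3-en-1-yl]prop-2-enal | CC1=CC[C@H](CC1)C(=C)C=O | intermediate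
6 | 2-[(1S)-4-methylcyclohex-3-en-1-yl]prop-2-enoic acid | CC1=CC[C@H](CC1)C(=C)C(=O)O | intermediate
7 | (1S,5S,8S)-8-chloro-8-methyl-4-methylidene-2-oxabicyclo[3.3.1]nonan-3-one | C=C1C(=O)O[C@H]2C[C@@H]1CC[C@]2(C)Cl | intermediate
8 | (1S,5S,8S)-8-chloro-8-methylspiro[2-oxabicyclo[3.3.1]nonane-4,3'-[1,2,4]trioxolan]-3-one (secondary ozonide, spiro centre as formed) | O=C1O[C@H]2C[C@H](CC[C@]2(C)Cl)C11OOCO1 | intermediate
9 | (1S,5S,8S)-8-chloro-8-methyl-2-oxabicyclo[3.3.1]nonane-3,4-dione | O=C1C(=O)O[C@H]2C[C@@H]1CC[C@]2(C)Cl | intermediate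
10 | 3-hydroxy-3-methylbutan-2-one | CC(=O)C(C)(C)O | starting material
11 | dilithium 3-methylbut-1-ene-2,3-diolate | [Li+].[Li+].[O-]C(=C)C(C)(C)[O-] | intermediate
12 | dilithium (1S,4S,5S,8S)-8-chloro-8-methyl-4-(3-methyl-3-oxido-2-oxobutyl)-3-oxo-2-oxabicyclo[3.3.1]nonan-4-olate | [Li+].[Li+].[O-][C@]1(CC(=O)C(C)(C)[O-])C(=O)O[C@H]2C[C@@H]1CC[C@]2(C)Cl | intermediate
13 | (3S)-3-[(1S,3S,4S)-4-chloro-3-hydroxy-4-methylcyclohexyl]-3-hydroxy-6,6-dimethyloxane-2,5-dione | O=C1OC(C)(C)C(=O)C[C@]1(O)[C@H]1CC[C@](C)(Cl)[C@@H](O)C1 | intermediate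
14 | (3S)-3-[(1S,4S)-4-chloro-4-methyl-3-oxocyclohexyl]-3-hydroxy-6,6-dimethyloxane-2,5-dione | O=C1OC(C)(C)C(=O)C[C@]1(O)[C@H]1CC[C@](C)(Cl)C(=O)C1 | intermediate
15 | (3S)-3-[(1S,4S)-4-chloro-4-methyl-3-oxocyclohexyl]-6,6-dimethyl-3-[(triethylsilyl)oxy]oxane-2,5-dione | O=C1OC(C)(C)C(=O)C[C@]1(O[Si](CC)(CC)CC)[C@H]1CC[C@](C)(Cl)C(=O)C1 | intermediate
16 | (3S,5S)-3-[(1S,3R,4S)-4-chloro-3-hydroxy-4-methylcyclohexyl]-5-hydroxy-6,6-dimethyl-3-[(triethylsilyl)oxy]oxan-2-one | O=C1OC(C)(C)[C@@H](O)C[C@]1(O[Si](CC)(CC)CC)[C@H]1CC[C@](C)(Cl)[C@H](O)C1 | intermediate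
17 | (3S,5R)-5-bromo-3-[(1S,3S,4S)-3-bromo-4-chloro-4-methylcyclohexyl]-6,6-dimethyl-3-[(triethylsilyl)oxy]oxan-2-one | O=C1OC(C)(C)[C@H](Br)C[C@]1(O[Si](CC)(CC)CC)[C@H]1CC[C@](C)(Cl)[C@@H](Br)C1 | intermediate
18 | {[(3S,5R)-5-bromo-3-[(1S,3S,4S)-3-bromo-4-chloro-4-methylcyclohexyl]-6,6-dimethyl-2-methylideneoxan-3-yl]oxy}triethylsilane | C=C1OC(C)(C)[C@H](Br)C[C@]1(O[Si](CC)(CC)CC)[C@H]1CC[C@](C)(Cl)[C@@H](Br)C1 | intermediate
19 | (3S,5R)-5-bromo-3-[(1S,3S,4S)-3-bromo-4-chloro-4-methylcyclohexyl]-6,6-dimethyl-2-methylideneoxan-3-ol | C=C1OC(C)(C)[C@H](Br)C[C@]1(O)[C@H]1CC[C@](C)(Cl)[C@@H](Br)C1 | target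

**Totals**
Total steps: 11. Longest linear sequence: 11 (1 to 19); compound 10 is bought and enters at step 5.

**Steps most likely to fail**

Step 9. Slow SN2 at two neopentyl-type centres may lose to E2 from the axial alkoxyphosphonium ions (antiperiplanar axial hydrogens at C4 and C2') or to methyl migration. Fallback: starting from 16, activation and displacement are separated. Tf2O and pyridine in CH2Cl2 at −30 °C should give the bis-triflate (3S,5S)-3-[(1S,3R,4S)-4-chloro-4-methyl-3-{[(trifluoromethyl)sulfonyl]oxy}cyclohexyl]-6,6-dimethyl-2-oxo-3-[(triethylsilyl)oxy]oxan-5-yl trifluoromethanesulfonate F6. Displacement with soluble, weakly basic Bu4NBr in toluene at 0 °C to rt, again with inversion at both centres, returns to 17.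

Step 3. Ene-type allylic chlorination or proton loss from the chloronium-like tertiary cation may outrun ring closure, since chlorine bridges poorly. Fallback: starting from 6, bromolactonization with NBS and NaHCO3 in CH2Cl2 (a well-bridged bromonium) gives (1S,5S,8S)-8-bromo-8-methyl-4-methylidene-2-oxabicyclo[3.3.1]nonan-3-one F1. Ozonolysis as in step 4 gives (1S,5S,8S)-8-bromo-8-methyl-2-oxabicyclo[3.3.1]nonane-3,4-dione F2. Treatment with the dianion of 10 as in step 5, but warming to 0 °C, lets the freed C3' alkoxide displace the anti tertiary bromide and gives the epoxide (3S)-3-hydroxy-6,6-dimethyl-3-[(1S,3S,6R)-6-methyl-7-oxabicyclo[4.1.0]heptan-3-yl]oxane-2,5-dione F3. HCl in Et2O at −30 °C opens the epoxide at the tertiary carbon with inversion and returns to 13.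

Step 5. Acyl transfer to the free tertiary alkoxide may occur before C–C bond formation, which opens the bicycle and removes the facial bias; retro-aldol of 12 before the ring switch, or poor exo/endo discrimination, are the other failure modes. Fallback: starting from 9 and 10, the two events are separated and no free alkoxide is present during C–C bond formation. Compound 10 is converted with Me3SiOTf and Et3N into 2,3-bis(trimethylsilyloxy)-3-methylbut-1-ene F4. A BF3·OEt2-mediated Mukaiyama aldol addition of F4 to 9 in CH2Cl2 at −78 °C (open transition state, larger nucleophile) gives (1S,4S,5S,8S)-8-chloro-4-hydroxy-8-methyl-4-{3-methyl-2-oxo-3-[(trimethylsilyl)oxy]butyl}-2-oxabicyclo[3.3.1]nonan-3-one F5. Bu4NF in THF at 0 °C then frees O1 and triggers the translactonization, returning to 13.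

**Further compounds**
F1 | step 3 | (1S,5S,8S)-8-bromo-8-methyl-4-methylidene-2-oxabicyclo[3.3.1]nonan-3-one | C=C1C(=O)O[C@H]2C[C@@H]1CC[C@]2(C)Br
F2 | step 3 | (1S,5S,8S)-8-bromo-8-methyl-2-oxabicyclo[3.3.1]nonane-3,4-dione | O=C1C(=O)O[C@H]2C[C@@H]1CC[C@]2(C)Br
F3 | step 3 | (3S)-3-hydroxy-6,6-dimethyl-3-[(1S,3S,6R)-6-methyl-7-oxabicyclo[4.1.0]heptan-3-yl]oxane-2,5-dione | O=C1OC(C)(C)C(=O)C[C@]1(O)[C@H]1CC[C@@]2(C)O[C@H]2C1
F4 | step 5 | 2,3-bis(trimethylsilyloxy)-3-methylbut-1-ene | C=C(O[Si](C)(C)C)C(C)(C)O[Si](C)(C)C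
F5 | step 5 | (1S,4S,5S,8S)-8-chloro-4-hydroxy-8-methyl-4-{3-methyl-2-oxo-3-[(trimethylsilyl)oxy]butyl}-2-oxabicyclo[3.3.1]nonan-3-one | C[Si](C)(C)OC(C)(C)C(=O)C[C@@]1(O)C(=O)O[C@H]2C[C@@H]1CC[C@]2(C)Cl
F6 | step 9 | (3S,5S)-3-[(1S,3R,4S)-4-chloro-4-methyl-3-{[(trifluoromethyl)sulfonyl]oxy}cyclohexyl]-6,6-dimethyl-2-oxo-3-[(triethylsilyl)oxy]oxan-5-yl trifluoromethanesulfonate | O=C1OC(C)(C)[C@@H](OS(=O)(=O)C(F)(F)F)C[C@]1(O[Si](CC)(CC)CC)[C@H]1CC[C@](C)(Cl)[C@H](OS(=O)(=O)C(F)(F)F)C1
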